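**Strategy.** Ring C is disconnected at C2–C3. C2 is attached to O1 and to ring B, so as the CH2 of an aryl benzyl ether its C–H bonds are activated twice over and placed for a six-membered closure onto a carbene at C3. A chiral divalent-rhodium carboxylate converts an α-diazoketone into that carbene, and insertion into the benzylic C–H bond forms C2–C3, closes ring C and sets C2 in one operation. The precursor is a 2-diazo-1-arylethanone whose aryl ring (future ring A) carries the ring B benzyl ether at O1, the preformed side chain at C8, the C7 methoxy group and a bulky silyl ether at O5. Every hydroxyl is silylated, so one fluoride step ends the synthesis.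

Key step: step 15

Remarks on the chemistry:
- Abbreviations: TBS = tert-butyldimethylsilyl, TIPS = tri(propan-2-yl)silyl, TES = triethylsilyl. Flavanone numbering (O1, C2, C3, C4, C5–C8; ring B positions primed) is used.
- Catalyst: the Rh2(PTTL)4 enantiomer that selects the benzylic hydrogen leading to (2S) is chosen by a trial run.
- Protecting groups: only silyl ethers are used (TIPS at O5, TBS on ring B, TES on the tertiary alcohol). After C2 is set, base would open ring C through the chalcone and scramble C2, and acid would endanger the tertiary alcohol/isopropenyl pair; buffered fluoride avoids both.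

**Ring A**

Step 1
Reactants: 1 1-(2,6-dihydroxy-4-methoxyphenyl)ethanone
Product: 2 1-(2,6-dihydroxy-3-iodo-4-methoxyphenyl)ethanone
Conditions: NIS (1.0 equiv), MeCN, 0 °C
Reagents that add atoms: N-iodosuccinimide, O=C1CCC(=O)N1I
Why: Electrophilic aromatic iodination; the two free ring positions of 1 are equivalent by symmetry, so mono-iodination can give only one product, and one equivalent of reagent at 0 °C limits di-iodination.

Step 2
Reactants: 2 1-(2,6-dihydroxy-3-iodo-4-methoxyphenyl)ethanone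
Product: 3 1-[2-hydroxy-3-iodo-4-methoxy-6-(TIPS-oxy)phenyl]ethanone
Conditions: i-Pr3SiCl (1.05 equiv), imidazole, DMF, 0 °C → rt
Reagents that add atoms: chlorotri(propan-2-yl)silane, CC(C)[Si](Cl)(C(C)C)C(C)C
Why: Imidazole-promoted O-silylation; the bulky silyl chloride should take the hydroxyl next to the ring hydrogen, while the hydroxyl wedged between iodine and the acetyl group is more hindered and stays chelated to the carbonyl, which also stops bis-silylation.

**Ring B**

Step 3
Reactants: 4 2,4-dihydroxybenzaldehyde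
Product: 5 2,4-bis(TBS-oxy)benzaldehyde
Conditions: t-BuMe2SiCl (2.5 equiv), imidazole, DMF, rt
Reagents that add atoms: tert-butylchlorodimethylsilane, CC(C)(C)[Si](C)(C)Cl
Why: Imidazole-promoted silyl ether formation at both phenols; the chelated 2-hydroxyl reacts more slowly but should go to completion with excess reagent in DMF.

Step 4
Reactants: 5 2,4-bis(TBS-oxy)benzaldehyde
Product: 6 [2,4-bis(TBS-oxy)phenyl]methanol
Conditions: i-Bu2AlH, CH2Cl2, −78 °C; aq. KNaC4H4O6
Reagents that add atoms: none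
Why: Hydride reduction of the aldehyde; the aluminium alkoxide formed at −78 °C is too weakly nucleophilic to take the neighbouring silyl group, so 1,4 oxygen-to-oxygen silyl migration is avoided.

Step 5
Reactants: 3 1-[2-hydroxy-3-iodo-4-methoxy-6-(TIPS-oxy)phenyl]ethanone; 6 [2,4-bis(TBS-oxy)phenyl]methanol
Product: 7 1-[2-{[2,4-bis(TBS-oxy)phenyl]methoxy}-3-iodo-4-methoxy-6-(TIPS-oxy)phenyl]ethanone
Conditions: PPh3, DIAD, THF, 0 °C → rt
Reagents that add atoms: none
Why: Mitsunobu etherification; the acidic, carbonyl-chelated phenol protonates the betaine and its phenoxide displaces the benzylic oxyphosphonium under neutral conditions that spare the aryl silyl ethers and the aryl iodide.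

**Side chain**

Step 6
Reactants: 8 (4S)-4-benzyl-1,3-oxazolidin-2-one; 9 3-methylbut-2-enoyl chloride
Product: 10 (4S)-4-benzyl-3-(3-methylbut-2-enoyl)-1,3-oxazolidin-2-one
Conditions: n-BuLi, THF, −78 °C; then 9, −78 → 0 °C
Reagents that add atoms: none
Why: N-Acylation of the lithiated oxazolidinone with the acid chloride, the standard entry to Evans imides.

Step 7
Reactants: 10 (4S)-4-benzyl-3-(3-methylbut-2-enoyl)-1,3-oxazolidin-2-one; 11 1-bromo-3-methylbut-2-ene
Product: 12 (4S)-4-benzyl-3-[(2S)-5-methyl-2-(prop-1-en-2-yl)hex-4-enoyl]-1,3-oxazolidin-2-one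
Conditions: NaN(SiMe3)2, THF, −78 °C; then 11, −78 → −40 °C
Reagents that add atoms: none
Why: Evans asymmetric alkylation; γ-deprotonation gives the chelated Z-configured sodium dienolate, which is alkylated at the α-carbon (deconjugative alkylation) on the face opposite the C4 benzyl group, setting the (2S) centre that becomes the (2R) side-chain centre of the target (same spatial arrangement, changed substituent priorities).

Step 8
Reactants: 12 (4S)-4-benzyl-3-[(2S)-5-methyl-2-(prop-1-en-2-yl)hex-4-enoyl]-1,3-oxazolidin-2-one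
Product: 13 (4S)-4-benzyl-3-[(2S)-3-(3,3-dimethyloxiran-2-yl)-2-(prop-1-en-2-yl)propanoyl]-1,3-oxazolidin-2-one (both epoxide epimers)
Conditions: mCPBA (1.05 equiv), NaHCO3, CH2Cl2, 0 °C
Reagents that add atoms: 3-chloroperoxybenzoic acid, O=C(OO)c1cccc(Cl)c1
Why: Prilezhaev epoxidation; the trisubstituted alkene is markedly more nucleophilic than the 1,1-disubstituted isopropenyl group, which is also deactivated by the adjacent acyl-bearing carbon, and the epoxide configuration is irrelevant because that centre is removed in step 9.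

Step 9
Reactants: 13 (4S)-4-benzyl-3-[(2S)-3-(3,3-dimethyloxiran-2-yl)-2-(prop-1-en-2-yl)propanoyl]-1,3-oxazolidin-2-one
Product: 14 (2S)-5-methyl-2-(prop-1-en-2-yl)hexane-1,5-diol
Conditions: LiAlH4, THF, 0 °C → rt
Reagents that add atoms: none
Why: Hydride reduction; LiAlH4 cleaves the imide reductively to the primary alcohol and opens the epoxide by SN2 attack at its less substituted carbon to give the tertiary alcohol, leaving the stereocentre and the isopropenyl group untouched.

Step 10
Reactants: 14 (2S)-5-methyl-2-(prop-1-en-2-yl)hexane-1,5-diol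
Product: 15 (5S)-6-iodo-2-methyl-5-(prop-1-en-2-yl)hexan-2-ol
Conditions: I2, PPh3, imidazole, CH2Cl2, 0 °C
Reagents that add atoms: iodine, II
Why: Appel-type iodination; only the primary hydroxyl forms an oxyphosphonium salt that iodide can displace, the tertiary hydroxyl being too hindered to react at 0 °C.

Step 11
Reactants: 15 (5S)-6-iodo-2-methyl-5-(prop-1-en-2-yl)hexan-2-ol
Product: 16 triethyl{[(5S)-6-iodo-2-methyl-5-(prop-1-en-2-yl)hexan-2-yl]oxy}silane
Conditions: Et3SiOTf, 2,6-lutidine, CH2Cl2, −78 → 0 °C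
Reagents that add atoms: triethylsilyl trifluoromethanesulfonate, CC[Si](CC)(CC)OS(=O)(=O)C(F)(F)F
Why: Silyl triflate silylation of a tertiary alcohol with a hindered pyridine base; the primary iodide is inert to these conditions.

**Assembly, key step and deprotection**

Step 12
Reactants: 16 triethyl{[(5S)-6-iodo-2-methyl-5-(prop-1-en-2-yl)hexan-2-yl]oxy}silane; 7 1-[2-{[2,4-bis(TBS-oxy)phenyl]methoxy}-3-iodo-4-methoxy-6-(TIPS-oxy)phenyl]ethanone
Product: 18 1-[2-{[2,4-bis(TBS-oxy)phenyl]methoxy}-4-methoxy-3-[(2R)-5-methyl-2-(prop-1-en-2-yl)-5-(TES-oxy)hexyl]-6-(TIPS-oxy)phenyl]ethanone, via alkylzinc iodide 17 (not isolated)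
Conditions: Zn dust (activated by Me3SiCl/BrCH2CH2Br), LiCl, THF, 40 °C; then 7, Pd(OAc)2 (5 mol %), SPhos (10 mol %), THF, 50 °C
Reagents that add atoms: none
Why: Negishi cross-coupling; zinc inserts into the primary C–I bond and the alkylzinc iodide transmetalates to the arylpalladium iodide from 7, the bulky biarylphosphine promoting oxidative addition and fast reductive elimination at the doubly ortho-substituted carbon ahead of β-hydride elimination, while the stereocentre β to zinc is not involved and the ketone and silyl ethers tolerate organozinc reagents.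

Step 13
Reactants: 18 1-[2-{[2,4-bis(TBS-oxy)phenyl]methoxy}-4-methoxy-3-[(2R)-5-methyl-2-(prop-1-en-2-yl)-5-(TES-oxy)hexyl]-6-(TIPS-oxy)phenyl]ethanone
Product: 19 1-[2-{[2,4-bis(TBS-oxy)phenyl]methoxy}-4-methoxy-3-[(2R)-5-methyl-2-(prop-1-en-2-yl)-5-(TES-oxy)hexyl]-6-(TIPS-oxy)phenyl]-4,4,4-trifluorobutane-1,3-dione
Conditions: LiN(SiMe3)2 (2.2 equiv), THF, −78 °C; CF3CO2CH2CF3; aq. NH4Cl quench
Reagents that add atoms: 2,2,2-trifluoroethyl trifluoroacetate, O=C(OCC(F)(F)F)C(F)(F)F
Why: Crossed Claisen condensation; the kinetic lithium enolate of the methyl ketone is acylated by the trifluoroacetate ester, which activates the methyl group for diazo transfer.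

Step 14
Reactants: 19 1-[2-{[2,4-bis(TBS-oxy)phenyl]methoxy}-4-methoxy-3-[(2R)-5-methyl-2-(prop-1-en-2-yl)-5-(TES-oxy)hexyl]-6-(TIPS-oxy)phenyl]-4,4,4-trifluorobutane-1,3-dione
Product: 20 2-diazo-1-[2-{[2,4-bis(TBS-oxy)phenyl]methoxy}-4-methoxy-3-[(2R)-5-methyl-2-(prop-1-en-2-yl)-5-(TES-oxy)hexyl]-6-(TIPS-oxy)phenyl]ethanone
Conditions: 4-acetamidobenzenesulfonyl azide, Et3N, H2O (1 equiv), MeCN, rt
Reagents that add atoms: 4-acetamidobenzenesulfonyl azide, CC(=O)Nc1ccc(cc1)S(=O)(=O)N=[N+]=[N-]
Why: Detrifluoroacetylative diazo transfer (Regitz–Danheiser type); the diketone enolate adds to the sulfonyl azide and the triazoline collapses with transfer of the trifluoroacetyl group to the sulfonamide nitrogen, leaving the α-diazoketone under mildly basic conditions that the TIPS and TBS aryl ethers should withstand.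

Step 15
Reactants: 20 2-diazo-1-[2-{[2,4-bis(TBS-oxy)phenyl]methoxy}-4-methoxy-3-[(2R)-5-methyl-2-(prop-1-en-2-yl)-5-(TES-oxy)hexyl]-6-(TIPS-oxy)phenyl]ethanone
Product: 21 (2S)-2-[2,4-bis(TBS-oxy)phenyl]-7-methoxy-8-[(2R)-5-methyl-2-(prop-1-en-2-yl)-5-(TES-oxy)hexyl]-5-(TIPS-oxy)-2,3-dihydro-4H-chromen-4-one
Conditions: Rh2(PTTL)4 (dirhodium tetrakis[N-phthaloyl-tert-leucinate], 2 mol %, the enantiomer that delivers 21), toluene, 4 Å MS, 0 °C, slow addition of 20
Reagents that add atoms: none
Why: The divalent rhodium carboxylate expels N2 from 20 to give an electrophilic rhodium carbenoid at C3, which inserts into the benzylic C2–H bond through a concerted three-centre transition state with hydride-transfer character, the developing positive charge at C2 being stabilised by O1 and by the bis(silyloxy)phenyl ring. The closest known reaction type is the dirhodium tetracarboxylate-catalysed intramolecular C–H insertion of 2-alkoxyaryl α-diazoketones to chroman-4-ones. Ring C closes as a six-membered ring by 1,6-insertion, because the atom a five-membered closure would need is O1, which carries no hydrogen. The new C2 stereocentre is set by the chiral N-phthaloyl-tert-leucinate ligands, which distinguish the two diastereotopic benzylic hydrogens; the remote side-chain centre is not expected to interfere, and a minor C2 epimer would be a diastereomer removable by chromatography. The step needs C–H insertion to beat attack of O1 on the carbenoid (oxonium ylide, then Stevens 1,2-benzyl shift to a benzofuranone) and any reaction at O5; this should be secured by the O1 ether being flanked by the acyl group and the C8 chain, the strongly hydridic C2–H bond, the TIPS group at O5 (no activated C–H, shielded oxygen) and the isopropenyl group being held too far away for cyclopropanation.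

Step 16
Reactants: 21 (2S)-2-[2,4-bis(TBS-oxy)phenyl]-7-methoxy-8-[(2R)-5-methyl-2-(prop-1-en-2-yl)-5-(TES-oxy)hexyl]-5-(TIPS-oxy)-2,3-dihydro-4H-chromen-4-one
Product: 22 (2S)-2-(2,4-dihydroxyphenyl)-5-hydroxy-8-[(2R)-5-hydroxy-5-methyl-2-(prop-1-en-2-yl)hexyl]-7-methoxy-2,3-dihydro-4H-chromen-4-one
Conditions: HF·pyridine, pyridine, THF, 0 °C → rt
Reagents that add atoms: none
Why: Fluoride-driven global desilylation with pyridine-buffered HF; all four Si–O bonds are cleaved without the base that would open ring C via the chalcone and scramble C2, and without the strong acid that would ionise the tertiary alcohol or protonate the isopropenyl group.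

**Compound list**

1 | 1-(2,6-dihydroxy-4-methoxyphenyl)ethanone | COc1cc(O)c(C(C)=O)c(O)c1 | starting material
2 | 1-(2,6-dihydroxy-3-iodo-4-methoxyphenyl)ethanone | COc1cc(O)c(C(C)=O)c(O)c1I | intermediate
3 | 1-[2-hydroxy-3-iodo-4-methoxy-6-(TIPS-oxy)phenyl]ethanone | COc1cc(O[Si](C(C)C)(C(C)C)C(C)C)c(C(C)=O)c(O)c1I | intermediate
4 | 2,4-dihydroxybenzaldehyde | O=Cc1ccc(O)cc1O | starting material
5 | 2,4-bis(TBS-oxy)benzaldehyde | O=Cc1ccc(O[Si](C)(C)C(C)(C)C)cc1O[Si](C)(C)C(C)(C)C | intermediate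
6 | [2,4-bis(TBS-oxy)phenyl]methanol | OCc1ccc(O[Si](C)(C)C(C)(C)C)cc1O[Si](C)(C)C(C)(C)C | intermediate
7 | 1-[2-{[2,4-bis(TBS-oxy)phenyl]methoxy}-3-iodo-4-methoxy-6-(TIPS-oxy)phenyl]ethanone | COc1cc(O[Si](C(C)C)(C(C)C)C(C)C)c(C(C)=O)c(OCc2ccc(O[Si](C)(C)C(C)(C)C)cc2O[Si](C)(C)C(C)(C)C)c1I | intermediate
8 | (4S)-4-benzyl-1,3-oxazolidin-2-one | O=C1N[C@@H](Cc2ccccc2)CO1 | starting material
9 | 3-methylbut-2-enoyl chloride | CC(C)=CC(=O)Cl | starting material
10 | (4S)-4-benzyl-3-(3-methylbut-2-enoyl)-1,3-oxazolidin-2-one | CC(C)=CC(=O)N1[C@@H](Cc2ccccc2)COC1=O | intermediate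
11 | 1-bromo-3-methylbut-2-ene | CC(C)=CCBr | starting material
12 | (4S)-4-benzyl-3-[(2S)-5-methyl-2-(prop-1-en-2-yl)hex-4-enoyl]-1,3-oxazolidin-2-one | C=C(C)[C@H](CC=C(C)C)C(=O)N1[C@@H](Cc2ccccc2)COC1=O | intermediate
13 | (4S)-4-benzyl-3-[(2S)-3-(3,3-dimethyloxiran-2-yl)-2-(prop-1-en-2-yl)propanoyl]-1,3-oxazolidin-2-one (both epoxide epimers) | C=C(C)[C@H](CC1OC1(C)C)C(=O)N1[C@@H](Cc2ccccc2)COC1=O | intermediate
14 | (2S)-5-methyl-2-(prop-1-en-2-yl)hexane-1,5-diol | C=C(C)[C@H](CCC(C)(C)O)CO | intermediate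
15 | (5S)-6-iodo-2-methyl-5-(prop-1-en-2-yl)hexan-2-ol | C=C(C)[C@H](CCC(C)(C)O)CI | intermediate
16 | triethyl{[(5S)-6-iodo-2-methyl-5-(prop-1-en-2-yl)hexan-2-yl]oxy}silane | C=C(C)[C@H](CCC(C)(C)O[Si](CC)(CC)CC)CI | intermediate
17 | iodo{(2S)-5-methyl-2-(prop-1-en-2-yl)-5-(TES-oxy)hexyl}zinc | C=C(C)[C@H](CCC(C)(C)O[Si](CC)(CC)CC)C[Zn]I | intermediate
18 | 1-[2-{[2,4-bis(TBS-oxy)phenyl]methoxy}-4-methoxy-3-[(2R)-5-methyl-2-(prop-1-en-2-yl)-5-(TES-oxy)hexyl]-6-(TIPS-oxy)phenyl]ethanone | C=C(C)[C@H](CCC(C)(C)O[Si](CC)(CC)CC)Cc1c(OC)cc(O[Si](C(C)C)(C(C)C)C(C)C)c(C(C)=O)c1OCc1ccc(O[Si](C)(C)C(C)(C)C)cc1O[Si](C)(C)C(C)(C)C | intermediate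
19 | 1-[2-{[2,4-bis(TBS-oxy)phenyl]methoxy}-4-methoxy-3-[(2R)-5-methyl-2-(prop-1-en-2-yl)-5-(TES-oxy)hexyl]-6-(TIPS-oxy)phenyl]-4,4,4-trifluorobutane-1,3-dione | C=C(C)[C@H](CCC(C)(C)O[Si](CC)(CC)CC)Cc1c(OC)cc(O[Si](C(C)C)(C(C)C)C(C)C)c(C(=O)CC(=O)C(F)(F)F)c1OCc1ccc(O[Si](C)(C)C(C)(C)C)cc1O[Si](C)(C)C(C)(C)C | intermediate
20 | 2-diazo-1-[2-{[2,4-bis(TBS-oxy)phenyl]methoxy}-4-methoxy-3-[(2R)-5-methyl-2-(prop-1-en-2-yl)-5-(TES-oxy)hexyl]-6-(TIPS-oxy)phenyl]ethanone | C=C(C)[C@H](CCC(C)(C)O[Si](CC)(CC)CC)Cc1c(OC)cc(O[Si](C(C)C)(C(C)C)C(C)C)c(C(=O)C=[N+]=[N-])c1OCc1ccc(O[Si](C)(C)C(C)(C)C)cc1O[Si](C)(C)C(C)(C)C | intermediate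
21 | (2S)-2-[2,4-bis(TBS-oxy)phenyl]-7-methoxy-8-[(2R)-5-methyl-2-(prop-1-en-2-yl)-5-(TES-oxy)hexyl]-5-(TIPS-oxy)-2,3-dihydro-4H-chromen-4-one | C=C(C)[C@H](CCC(C)(C)O[Si](CC)(CC)CC)Cc1c(OC)cc(O[Si](C(C)C)(C(C)C)C(C)C)c2c1O[C@H](c1ccc(O[Si](C)(C)C(C)(C)C)cc1O[Si](C)(C)C(C)(C)C)CC2=O | intermediate
22 | (2S)-2-(2,4-dihydroxyphenyl)-5-hydroxy-8-[(2R)-5-hydroxy-5-methyl-2-(prop-1-en-2-yl)hexyl]-7-methoxy-2,3-dihydro-4H-chromen-4-one | C=C(C)[C@H](CCC(C)(C)O)Cc1c(OC)cc(O)c2c1O[C@H](c1ccc(O)cc1O)CC2=O | target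

**Step count and risks**

Total step count: 16. Longest linear sequence: 11 steps (steps 6–16, from 8 and 9).

Steps most likely to fail:

1. Step 15. The carbenoid may be captured by the O1 lone pair, the oxonium ylide then rearranging by benzyl 1,2-shift, or the two benzylic hydrogens may be poorly discriminated. The fallback closes ring C at O1–C2 by known chemistry. It sets out from 3: Negishi coupling of 3 with an excess of zinc reagent 17 (Pd(OAc)2, SPhos, THF, 50 °C; the phenol consumes one equivalent) should give the 2-hydroxyaryl methyl ketone F1. Double deprotonation with LiN(SiMe3)2 (THF, −78 °C) and aldol addition to aldehyde 5 should give the β-hydroxy ketone F2 as both carbinol epimers. Intramolecular Mitsunobu etherification (PPh3, DIAD, THF, 0 °C) should then form O1–C2 and deliver 21 together with the (2R)-epimer F3. The two are diastereomers and are separated by chromatography, and the route is rejoined at 21.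

2. Step 12. Transmetalation and reductive elimination may be slow at the doubly ortho-substituted arylpalladium, letting β-hydride elimination or hydrodeiodination take over, or zinc insertion may stall. The fallback sets out from 16 and 7 and returns at 18: iodine–lithium exchange on 16 (t-BuLi, Et2O, −78 °C) and capture with 9-methoxy-9-borabicyclo[3.3.1]nonane should give the lithium alkyl(methoxy)borate F4, which transfers its primary alkyl group to palladium without added base. B-alkyl Suzuki–Miyaura coupling with 7 (PdCl2(dppf), THF/DMF, 50 °C) should then give 18.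

3. Step 5. Displacement at the hindered, chelated phenol may be slow, so that the electron-rich benzylic oxyphosphonium is intercepted by the reduced azodicarboxylate. The fallback sets out from 6 and returns at 7: MsCl, Et3N, LiCl (THF, 0 °C) should convert 6 into the benzylic chloride F5, used at once. Ag2O in toluene at rt should then O-alkylate phenol 3 under neutral conditions (silver-assisted Williamson etherification) to give 7.

**Further compounds**

F1 | step 15 | 1-{2-hydroxy-4-methoxy-3-[(2R)-5-methyl-2-(prop-1-en-2-yl)-5-(TES-oxy)hexyl]-6-(TIPS-oxy)phenyl}ethanone | C=C(C)[C@H](CCC(C)(C)O[Si](CC)(CC)CC)Cc1c(OC)cc(O[Si](C(C)C)(C(C)C)C(C)C)c(C(C)=O)c1O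
F2 | step 15 | 3-[2,4-bis(TBS-oxy)phenyl]-3-hydroxy-1-{2-hydroxy-4-methoxy-3-[(2R)-5-methyl-2-(prop-1-en-2-yl)-5-(TES-oxy)hexyl]-6-(TIPS-oxy)phenyl}propan-1-one (both carbinol epimers) | C=C(C)[C@H](CCC(C)(C)O[Si](CC)(CC)CC)Cc1c(OC)cc(O[Si](C(C)C)(C(C)C)C(C)C)c(C(=O)CC(O)c2ccc(O[Si](C)(C)C(C)(C)C)cc2O[Si](C)(C)C(C)(C)C)c1O
F3 | step 15 | (2R)-2-[2,4-bis(TBS-oxy)phenyl]-7-methoxy-8-[(2R)-5-methyl-2-(prop-1-en-2-yl)-5-(TES-oxy)hexyl]-5-(TIPS-oxy)-2,3-dihydro-4H-chromen-4-one | C=C(C)[C@H](CCC(C)(C)O[Si](CC)(CC)CC)Cc1c(OC)cc(O[Si](C(C)C)(C(C)C)C(C)C)c2c1O[C@@H](c1ccc(O[Si](C)(C)C(C)(C)C)cc1O[Si](C)(C)C(C)(C)C)CC2=O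
F4 | step 12 | lithium 9-methoxy-9-{(2S)-5-methyl-2-(prop-1-en-2-yl)-5-(TES-oxy)hexyl}-9-boranuidabicyclo[3.3.1]nonane | C=C(C)[C@H](CCC(C)(C)O[Si](CC)(CC)CC)C[B-]1(OC)C2CCCC1CCC2.[Li+]
F5 | step 5 | 1-(chloromethyl)-2,4-bis(TBS-oxy)benzene | ClCc1ccc(O[Si](C)(C)C(C)(C)C)cc1O[Si](C)(C)C(C)(C)C
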